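Rings are lettered A (2,4,6-trihydroxyphenyl end) to G (3,4,5-trihydroxyphenyl end). Enabling feature: ring A is a phloroglucinol (OH on C1, C3, C5) whose C2 carries the ether oxygen to ring B. Its six carbons are therefore a folded hexanoate chain with an acyl carbon (chain C1), carbonyls at chain C3 and C5, and the aryloxy group on chain C6, and a bond from chain C6 to chain C1 regenerates the ring.
Cuts, in retrosynthetic order: sixteen O–CH3 bonds; the chain C1–C6 bond of ring A; the chain C4–C5 bond; the CH2–O bond to ring B; the aryl–O bonds at C2 of ring C (to D) and C2 of ring E (to F); the aryl–O bonds at C1 of rings C, E and G (to B, D and F).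
Forward: one boronic acid supplies rings C, E and G, syringaldehyde supplies rings B and F, and 3-hydroxy-4,5-dimethoxybenzaldehyde supplies ring D. One dimer aldehyde serves as both FG and BC; DE is joined to FG, BC is added, the chain is hung on ring B, and ring A is closed last.
Each formyl group deactivates its own ring, so iodination goes only to the neighbouring trimethoxyphenoxy ring, and it later becomes the next phenol by Baeyer–Villiger oxidation.
The chain C3 carbonyl travels as its methyl enol ether, so the ester is not switched off by a C2 enolate and the closure can run under reversible alkoxide conditions. This oxygen ends as a sixteenth methyl ether.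
Stereochemistry: the target has no stereocentre and no hindered axis is assumed. The only stereo-element on the way is the (E)-enol ether that holds chain C4 cis to the ester; it comes from the thermodynamic enol ether of methyl acetoacetate and disappears on aromatisation.

Key step: step 13

Remark: the acyclic precursor of ring A is drawn as its (E)-isomer. A (Z)-component would do no harm, because the double bond equilibrates through the C4 dienolate under the conditions of the ring closure.

Step 1
Reactants: 1 syringaldehyde (4-hydroxy-3,5-dimethoxybenzaldehyde); 2 3,4,5-trimethoxyphenylboronic acid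
Product: 3 3,5-dimethoxy-4-(3,4,5-trimethoxyphenoxy)benzaldehyde
Conditions: Cu(OAc)2 (1.5 equiv), pyridine, 4 Å MS, CH2Cl2, dry air, rt
Reagents that add atoms: none
Why: Chan–Lam O-arylation: the acidic phenoxide binds divalent copper, the electron-rich boronic acid transmetalates and the C–O bond forms by reductive elimination from trivalent copper at room temperature, a process known to accept acidic 2,6-disubstituted phenols and to leave formyl groups alone.

Step 2
Reactants: 3 3,5-dimethoxy-4-(3,4,5-trimethoxyphenoxy)benzaldehyde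
Product: 5 3,5-dimethoxy-4-(3,4,5-trimethoxyphenoxy)phenol (FG phenol), via FG formate 4 (not isolated)
Conditions: mCPBA, CH2Cl2, 0 °C to rt; then K2CO3 (cat.), MeOH, rt
Reagents that add atoms: mCPBA, O=C(OO)c1cccc(Cl)c1
Why: Baeyer–Villiger oxidation: as with 3,4,5-trialkoxybenzaldehydes the oxygenated aryl group migrates in preference to hydrogen, and formate 4 is cleaved by base-catalysed methanolysis without touching the ethers.

Step 3
Reactants: 3 3,5-dimethoxy-4-(3,4,5-trimethoxyphenoxy)benzaldehyde
Product: 6 4-(2-iodo-3,4,5-trimethoxyphenoxy)-3,5-dimethoxybenzaldehyde (BC iodide)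
Conditions: NIS (1.0 equiv), CF3CO2H (cat.), MeCN, 0 °C to rt, dark
Reagents that add atoms: N-iodosuccinimide, O=C1CCC(=O)N1I
Why: Electrophilic aromatic iodination with acid-activated NIS: the formyl group deactivates ring B, and the two free positions of the trimethoxyphenoxy ring are equivalent and lie ortho to the ether oxygen, so one equivalent of reagent should give a single mono-iodide.

Step 4
Reactants: 7 3-hydroxy-4,5-dimethoxybenzaldehyde; 2 3,4,5-trimethoxyphenylboronic acid
Product: 8 3,4-dimethoxy-5-(3,4,5-trimethoxyphenoxy)benzaldehyde (DE aldehyde)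
Conditions: Cu(OAc)2 (1.5 equiv), pyridine, 4 Å MS, CH2Cl2, dry air, rt
Reagents that add atoms: none
Why: Chan–Lam O-arylation as in step 1, here on a phenol with only one ortho substituent.

Step 5
Reactants: 8 3,4-dimethoxy-5-(3,4,5-trimethoxyphenoxy)benzaldehyde
Product: 9 3-(2-iodo-3,4,5-trimethoxyphenoxy)-4,5-dimethoxybenzaldehyde (DE iodide)
Conditions: NIS (1.0 equiv), CF3CO2H (cat.), MeCN, 0 °C to rt, dark
Reagents that add atoms: N-iodosuccinimide, O=C1CCC(=O)N1I
Why: Electrophilic aromatic iodination as in step 3, with ring D shielded by its formyl group and the two free positions of ring E equivalent.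

Step 6
Reactants: 9 DE iodide; 5 FG phenol
Product: 10 3-{2-[3,5-dimethoxy-4-(3,4,5-trimethoxyphenoxy)phenoxy]-3,4,5-trimethoxyphenoxy}-4,5-dimethoxybenzaldehyde (DEFG aldehyde)
Conditions: CuI (0.2 equiv), picolinic acid (0.4 equiv), K3PO4 (2 equiv), DMSO, 100 °C, Ar
Reagents that add atoms: none
Why: Ullmann-type C–O coupling: picolinate-ligated monovalent copper carries the unhindered, electron-rich phenoxide of 5 onto the aryl iodide, this catalyst system is designed for ortho-substituted partners, the classical Ullmann preparation of permethylated phlorethols from 2-halo-1,3-dialkoxybenzenes shows that halides flanked by two oxygens do couple, and the non-enolisable aldehyde is inert.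

Step 7
Reactants: 10 DEFG aldehyde
Product: 12 3-{2-[3,5-dimethoxy-4-(3,4,5-trimethoxyphenoxy)phenoxy]-3,4,5-trimethoxyphenoxy}-4,5-dimethoxyphenol (DEFG phenol), via DEFG formate 11 (not isolated)
Conditions: mCPBA, CH2Cl2, 0 °C to rt; then K2CO3 (cat.), MeOH, rt
Reagents that add atoms: mCPBA, O=C(OO)c1cccc(Cl)c1
Why: Baeyer–Villiger oxidation in which the para-methoxy group of ring D promotes aryl migration, followed by methanolysis of the formate; no iodide is left in the molecule that the peracid could oxidise.

Step 8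
Reactants: 6 BC iodide; 12 DEFG phenol
Product: 13 BCDEFG aldehyde (compound 6 with the iodine replaced by the oxygen-bound aryl residue of phenol 12; fifteen methoxy groups)
Conditions: CuI (0.3 equiv), picolinic acid (0.6 equiv), K3PO4 (2 equiv), DMSO, 100 °C, Ar; 6 in excess
Reagents that add atoms: none
Why: Ullmann-type C–O coupling of the same kind as step 6, since the phenol oxygen on C1 of ring D has two ortho hydrogens and all the steric load sits on the iodide, which is the cheaper partner and can be used in excess.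

Step 9
Reactants: 13 BCDEFG aldehyde
Product: 15 BCDEFG phenol (written ArOH from here on; Ar is bonded through C1 of ring B), via BCDEFG formate 14 (not isolated)
Conditions: mCPBA, CH2Cl2, 0 °C to rt; then K2CO3 (cat.), MeOH, rt
Reagents that add atoms: mCPBA, O=C(OO)c1cccc(Cl)c1
Why: Baeyer–Villiger oxidation and formate methanolysis on a ring B with the same substitution as in step 2, all other rings being fully etherified and without an oxidisable carbonyl.

Step 10
Reactants: 15 BCDEFG phenol ArOH; 16 2-bromo-N-methoxy-N-methylacetamide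
Product: 17 2-(ArO)-N-methoxy-N-methylacetamide
Conditions: K2CO3, DMF, rt to 50 °C
Reagents that add atoms: none
Why: Williamson ether synthesis (SN2 of an unhindered phenoxide on an α-bromo amide), which lays down the future ring A C2–O bond as a simple alkyl aryl ether before that carbon becomes crowded.

Step 11
Reactants: 18 methyl acetoacetate
Product: 19 methyl (E)-3-methoxybut-2-enoate
Conditions: HC(OMe)3, H2SO4 (cat.), MeOH, rt; distillation
Reagents that add atoms: trimethyl orthoformate, COC(OC)OC
Why: Acid-catalysed enol ether formation from a β-keto ester with an orthoformate, which gives the conjugated (E)-isomer (methoxy trans to the ester, methyl cis to it) as the thermodynamic product.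

Step 12
Reactants: 17 2-(ArO)-N-methoxy-N-methylacetamide; 19 methyl (E)-3-methoxybut-2-enoate
Product: 22 methyl (E)-6-(ArO)-3-methoxy-5-oxohex-2-enoate, via lithium dienolate 20 (not isolated), via chelated adduct 21 (not isolated)
Conditions: 19 (3 equiv), LiN(iPr)2 (3 equiv), THF, −78 °C; then 17, −78 to −40 °C; AcOH quench at −78 °C
Reagents that add atoms: none
Why: Weinreb ketone synthesis with a vinylogous ester enolate: the 3-methoxy group polarises dienolate 20 towards its terminal CH2, as in the γ-selective aldol and acylation reactions of 3-alkoxycrotonate dienolates and their silyl ketene acetals, and adduct 21 releases the ketone only on the acidic quench, so neither over-addition nor early lactonisation should intervene.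

Step 13
Reactants: 22 methyl (E)-6-(ArO)-3-methoxy-5-oxohex-2-enoate
Product: 24 2-(ArO)-5-methoxybenzene-1,3-diol, via cyclohexenedione 23 (not isolated)
Conditions: NaOMe (6 equiv), MeOH (dilute), sealed tube, 130 °C, Ar; then aq HCl
Reagents that add atoms: none
Why: In hot methanolic NaOMe 22 is deprotonated reversibly at C4 and C6; the C6 enolate, favoured by the inductive pull of the aryloxy oxygen, adds to the C1 ester carbonyl that the (E)-C2=C3 bond holds cis to C4, methoxide leaves, and cyclohexenedione 23 enolises at once to resorcinol 24, held as its phenoxide until the acid quench. This is an intramolecular Claisen (Dieckmann-type) condensation whose closest known relative is the conversion of 4-methoxy-6-methyl-2-pyranone, by way of ring-opened methyl 3-methoxy-5-oxohex-2-enoate, into 5-methoxyresorcinol with sodium methoxide in hot methanol, the flask counterpart of the closure performed by type 3 polyketide synthases. Ring A closes in the 6-(enolexo)-exo-trig mode with C1–C6 as the only new skeletal bond. The C6 stereocentre of 23 is transient and is erased on aromatisation, so nothing has to be controlled. The selectivity required is C-acylation by C6 over O-acylation by the C5 enolate oxygen, and it is secured thermodynamically: lactonisation to the 4-methoxy-2-pyranone, E/Z isomerisation and retro-Claisen cleavage of C4–C5 are all reversible in methoxide–methanol, whereas aromatisation is not. The C3 enol ether is essential, because the free 3,5-dioxo ester would be deprotonated at C2, which turns the ester into an unreactive enolate (a polyanion made with LiN(iPr)2 has the same defect), and its pyranone would be parked as an inert 4-oxide salt; C2 is vinylic and C4 could only close a four-membered ring, so no other carbocyclisation competes.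

Step 14
Reactants: 24 2-(ArO)-5-methoxybenzene-1,3-diol
Product: 25 CNP0130704.0 (target heptamer, eighteen free hydroxyls)
Conditions: BBr3 (40 equiv), CH2Cl2, −78 °C to rt, Ar; then H2O, 0 °C; reversed-phase chromatography with degassed solvents
Reagents that add atoms: none
Why: Lewis-acid cleavage of aryl methyl ethers: BBr3 complexes each methoxy oxygen and bromide removes the methyl group by SN2, the diaryl ether bonds offer no sp3 carbon and stay intact, and exclusion of air during reaction and work-up guards the polyphenol against oxidation.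

Compound list
1 | syringaldehyde (4-hydroxy-3,5-dimethoxybenzaldehyde) | COc1cc(C=O)cc(OC)c1O | starting material
2 | 3,4,5-trimethoxyphenylboronic acid | COc1cc(B(O)O)cc(OC)c1OC | starting material
3 | 3,5-dimethoxy-4-(3,4,5-trimethoxyphenoxy)benzaldehyde | O=Cc1cc(OC)c(Oc2cc(OC)c(OC)c(OC)c2)c(OC)c1 | intermediate
4 | 3,5-dimethoxy-4-(3,4,5-trimethoxyphenoxy)phenyl formate (FG formate) | O=COc1cc(OC)c(Oc2cc(OC)c(OC)c(OC)c2)c(OC)c1 | intermediate
5 | 3,5-dimethoxy-4-(3,4,5-trimethoxyphenoxy)phenol (FG phenol) | Oc1cc(OC)c(Oc2cc(OC)c(OC)c(OC)c2)c(OC)c1 | intermediate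
6 | 4-(2-iodo-3,4,5-trimethoxyphenoxy)-3,5-dimethoxybenzaldehyde (BC iodide) | O=Cc1cc(OC)c(Oc2cc(OC)c(OC)c(OC)c2I)c(OC)c1 | intermediate
7 | 3-hydroxy-4,5-dimethoxybenzaldehyde | COc1cc(C=O)cc(O)c1OC | starting material
8 | 3,4-dimethoxy-5-(3,4,5-trimethoxyphenoxy)benzaldehyde (DE aldehyde) | O=Cc1cc(OC)c(OC)c(Oc2cc(OC)c(OC)c(OC)c2)c1 | intermediate
9 | 3-(2-iodo-3,4,5-trimethoxyphenoxy)-4,5-dimethoxybenzaldehyde (DE iodide) | O=Cc1cc(OC)c(OC)c(Oc2cc(OC)c(OC)c(OC)c2I)c1 | intermediate
10 | DEFG aldehyde | O=Cc1cc(OC)c(OC)c(Oc2cc(OC)c(OC)c(OC)c2Oc2cc(OC)c(Oc3cc(OC)c(OC)c(OC)c3)c(OC)c2)c1 | intermediate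
11 | DEFG formate | O=COc1cc(OC)c(OC)c(Oc2cc(OC)c(OC)c(OC)c2Oc2cc(OC)c(Oc3cc(OC)c(OC)c(OC)c3)c(OC)c2)c1 | intermediate
12 | DEFG phenol | Oc1cc(OC)c(OC)c(Oc2cc(OC)c(OC)c(OC)c2Oc2cc(OC)c(Oc3cc(OC)c(OC)c(OC)c3)c(OC)c2)c1 | intermediate
13 | BCDEFG aldehyde | O=Cc1cc(OC)c(Oc2cc(OC)c(OC)c(OC)c2Oc2cc(OC)c(OC)c(Oc3cc(OC)c(OC)c(OC)c3Oc3cc(OC)c(Oc4cc(OC)c(OC)c(OC)c4)c(OC)c3)c2)c(OC)c1 | intermediate
14 | BCDEFG formate | O=COc1cc(OC)c(Oc2cc(OC)c(OC)c(OC)c2Oc2cc(OC)c(OC)c(Oc3cc(OC)c(OC)c(OC)c3Oc3cc(OC)c(Oc4cc(OC)c(OC)c(OC)c4)c(OC)c3)c2)c(OC)c1 | intermediate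
15 | BCDEFG phenol (ArOH) | Oc1cc(OC)c(Oc2cc(OC)c(OC)c(OC)c2Oc2cc(OC)c(OC)c(Oc3cc(OC)c(OC)c(OC)c3Oc3cc(OC)c(Oc4cc(OC)c(OC)c(OC)c4)c(OC)c3)c2)c(OC)c1 | intermediate
16 | 2-bromo-N-methoxy-N-methylacetamide | CON(C)C(=O)CBr | starting material
17 | 2-(ArO)-N-methoxy-N-methylacetamide | CON(C)C(=O)COc1cc(OC)c(Oc2cc(OC)c(OC)c(OC)c2Oc2cc(OC)c(OC)c(Oc3cc(OC)c(OC)c(OC)c3Oc3cc(OC)c(Oc4cc(OC)c(OC)c(OC)c4)c(OC)c3)c2)c(OC)c1 | intermediate
18 | methyl acetoacetate | COC(=O)CC(C)=O | starting material
19 | methyl (E)-3-methoxybut-2-enoate | COC(=O)/C=C(/OC)C | intermediate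
20 | lithium dienolate of 19 (lithium 1,3-dimethoxybuta-1,3-dien-1-olate) | [Li+].C=C(OC)C=C([O-])OC | intermediate
21 | lithium-chelated tetrahedral adduct of 20 and 17 (racemic at the carbinolamine carbon) | [Li+].COC(=O)/C=C(/OC)CC([O-])(N(C)OC)COc1cc(OC)c(Oc2cc(OC)c(OC)c(OC)c2Oc2cc(OC)c(OC)c(Oc3cc(OC)c(OC)c(OC)c3Oc3cc(OC)c(Oc4cc(OC)c(OC)c(OC)c4)c(OC)c3)c2)c(OC)c1 | intermediate
22 | methyl (E)-6-(ArO)-3-methoxy-5-oxohex-2-enoate | COC(=O)/C=C(/OC)CC(=O)COc1cc(OC)c(Oc2cc(OC)c(OC)c(OC)c2Oc2cc(OC)c(OC)c(Oc3cc(OC)c(OC)c(OC)c3Oc3cc(OC)c(Oc4cc(OC)c(OC)c(OC)c4)c(OC)c3)c2)c(OC)c1 | intermediate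
23 | 6-(ArO)-3-methoxycyclohex-2-ene-1,5-dione (racemic, transient) | COC1=CC(=O)C(C(=O)C1)Oc1cc(OC)c(Oc2cc(OC)c(OC)c(OC)c2Oc2cc(OC)c(OC)c(Oc3cc(OC)c(OC)c(OC)c3Oc3cc(OC)c(Oc4cc(OC)c(OC)c(OC)c4)c(OC)c3)c2)c(OC)c1 | intermediate
24 | 2-(ArO)-5-methoxybenzene-1,3-diol | COc1cc(O)c(c(O)c1)Oc1cc(OC)c(Oc2cc(OC)c(OC)c(OC)c2Oc2cc(OC)c(OC)c(Oc3cc(OC)c(OC)c(OC)c3Oc3cc(OC)c(Oc4cc(OC)c(OC)c(OC)c4)c(OC)c3)c2)c(OC)c1 | intermediate
25 | CNP0130704.0 | Oc1cc(O)c(Oc2cc(O)c(Oc3cc(O)c(O)c(O)c3Oc3cc(O)c(O)c(Oc4cc(O)c(O)c(O)c4Oc4cc(O)c(Oc5cc(O)c(O)c(O)c5)c(O)c4)c3)c(O)c2)c(O)c1 | target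

Total step count: 14. Longest linear sequence: 10 steps (1, 2, 6, 7, 8, 9, 10, 12, 13, 14).

Steps most likely to fail

Step 13. The substrate may rest as its C4 extended enolate or as the pyranone, so that carbocyclisation is too slow at temperatures the α-aryloxy ketone tolerates. Loss of aryloxide or irreversible consumption of the C4–C5 cleavage fragments could then drain the material. Fallback: setting out from phenol 15, ring A would be attached ready-made. Ullmann coupling with commercial 2-iodo-1,3,5-trimethoxybenzene (COc1cc(OC)c(I)c(OC)c1; CuI, picolinic acid, K3PO4, DMSO, 100 °C) is the same type of coupling as in steps 6 and 8. It should give the octadecamethyl ether of the target F1, and BBr3 as in step 14 comes back to the route at 25.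

Step 8. Substitution at an iodide flanked by a methoxy group and a bulky aryloxy group may be slower than hydrodeiodination or decay of the catalyst, above all with a tetrameric phenol. Step 6 is the same reaction on smaller partners and should be the easier case. Fallback: setting out from iodide 6 and phenol 12, the roles of the partners are exchanged, so that the crowded ring carries the oxygen and the open ring the leaving group.
- Miyaura borylation of 6 (B2pin2, PdCl2(dppf), KOAc, dioxane, 90 °C) should give the pinacol boronate F2.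
- Mild oxidation (NaBO3·4H2O, THF–H2O, rt) should then give the hindered ring C phenol F3.
- Phenol 12 is converted with Tf2O and pyridine into the DEFG aryl triflate F4.
- Palladium-catalysed C–O coupling of F3 with F4 (Pd(OAc)2, t-BuXPhos, K3PO4, toluene, 100 °C) benefits from easy oxidative addition at the unhindered triflate, and the bulky phenoxide speeds reductive elimination. It comes back to the route at aldehyde 13.

Step 12. The dienolate may attack through its α-carbon instead of the terminal CH2, or may merely enolise amide 17 and return it unchanged. Fallback: setting out from phenol 15, the whole six-carbon unit is brought in by O-alkylation instead of C-acylation.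
- Commercial 4-methoxy-6-methyl-2H-pyran-2-one is brominated on the methyl group (Wohl–Ziegler bromination; NBS, dibenzoyl peroxide, PhCF3, reflux) to 6-(bromomethyl)-4-methoxy-2H-pyran-2-one F5.
- Phenol 15 is alkylated with F5 (K2CO3, acetone, reflux) to 6-(ArO-methyl)-4-methoxy-2H-pyran-2-one F6.
- Methanolic NaOMe opens the lactone of F6 at its carbonyl, with the ring double bond already holding C4 cis to the ester. This comes back to the route at 22, which can be taken straight on under the conditions of step 13.

Further compounds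
F1 | step 13 | octadecamethyl ether of the target (2-(ArO)-1,3,5-trimethoxybenzene) | COc1cc(OC)c(c(OC)c1)Oc1cc(OC)c(Oc2cc(OC)c(OC)c(OC)c2Oc2cc(OC)c(OC)c(Oc3cc(OC)c(OC)c(OC)c3Oc3cc(OC)c(Oc4cc(OC)c(OC)c(OC)c4)c(OC)c3)c2)c(OC)c1
F2 | step 8 | 3,5-dimethoxy-4-[3,4,5-trimethoxy-2-(4,4,5,5-tetramethyl-1,3,2-dioxaborolan-2-yl)phenoxy]benzaldehyde | O=Cc1cc(OC)c(Oc2cc(OC)c(OC)c(OC)c2B3OC(C)(C)C(C)(C)O3)c(OC)c1
F3 | step 8 | 4-(2-hydroxy-3,4,5-trimethoxyphenoxy)-3,5-dimethoxybenzaldehyde | O=Cc1cc(OC)c(Oc2cc(OC)c(OC)c(OC)c2O)c(OC)c1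
F4 | step 8 | DEFG aryl trifluoromethanesulfonate (triflate of 12) | O=S(=O)(Oc1cc(OC)c(OC)c(Oc2cc(OC)c(OC)c(OC)c2Oc2cc(OC)c(Oc3cc(OC)c(OC)c(OC)c3)c(OC)c2)c1)C(F)(F)F
F5 | step 12 | 6-(bromomethyl)-4-methoxy-2H-pyran-2-one | COC1=CC(=O)OC(CBr)=C1
F6 | step 12 | 6-(ArO-methyl)-4-methoxy-2H-pyran-2-one | COC1=CC(=O)OC(=C1)COc1cc(OC)c(Oc2cc(OC)c(OC)c(OC)c2Oc2cc(OC)c(OC)c(Oc3cc(OC)c(OC)c(OC)c3Oc3cc(OC)c(Oc4cc(OC)c(OC)c(OC)c4)c(OC)c3)c2)c(OC)c1
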